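The vessel and its timing are what differ between these four runs, with the same charge in each.

    precatalyst → free catalyst (k1 = 0.206 s⁻¹)
    2 substrate → self-condensation product (k2 = 6.95 × 10⁻⁴ M⁻¹ s⁻¹)
    free catalyst + target → free catalyst + over-reaction product (k3 = 1140 M⁻¹ s⁻¹)
    catalyst intermediate → free catalyst + target (k4 = 627 s⁻¹)
    substrate + free catalyst ⇌ catalyst intermediate (K5 = 28.1 M⁻¹, k5 = 1060 M⁻¹ s⁻¹)

| flask | substrate | precatalyst | remark | time |
|---|---|---|---|---|
| birch | 0.050 M | 0.10 mM | a single well-mixed tank run continuously and read at steady state, 250 s in it on average |  |
| cedar | 0.050 M | 0.10 mM | everything together in a closed stirred flask, run for 50 s | 50 s |
| oak | 0.050 M | 0.10 mM | one stirred flow tank at steady state, fed with the mixture as stated, mean residence time 50 s |  |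
| maple | 0.050 M (fed, over 50.0 s) | 0.10 mM | all but substrate at the start; substrate goes in evenly over 50.0 s, the run ends at 50 s | 50 s |

- in percentages every species weighs as the substrate in it: one self-condensation product counts as two
- two of one species on the left: rate k times its square, two consumed each time
- the stated concentrations are those of everything mixed, before any reaction; amounts are the same in each set-up
- the feed brings no volume worth counting
- run time (cedar): 50 s

- the set-up with the highest amount of target at the outlet or at the end, in percent of the substrate put in ("none" if the first two lie within 2 percentage points) (birch / cedar / oak / maple / none)
- amount of target at the outlet or at the end, in percent of the substrate put in, birch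
- amount of target at the outlet or at the end, in percent of the substrate put in, cedar
- amount of target at the outlet or at the end, in percent of the substrate put in, oak
- amount of target at the outlet or at the end, in percent of the substrate put in, maple

I counted turnovers. Self-condensation's first half-life of 14400 s was longer than the 250 s of the longest run, so I set it aside. The precatalyst I kept, with its mean life of 4.85 s before it turns into free catalyst. The intermediate goes forward at 627 s⁻¹ and returns at 37.7 s⁻¹, so I used the steady-state constant 1000 M⁻¹ s⁻¹ for substrate going to target. This makes substrate pseudo-first-order at a given catalyst level. The selectivity factor, target's loss constant over that one, was 1.14. For 50 s I reckoned 5.00: the turnover count, which is the effective constant times the catalyst charge times the time in the vessel. That plain count takes the whole charge as active, so I corrected it for activation in each vessel where the lag counted.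

First I turned the time in a tank. A tank leaves a substrate fraction of one over (one plus the count). Its target fraction is the count over the product of (one plus the count) and (one plus the selectivity factor times the count). In a tank the active share of the catalyst charge is k1 times the residence time, over one plus that product, so oak's count came down to 4.56 and gave 13.2 %. Birch had a count of 24.5 and gave 3.32 %.

Next I closed the vessel at the same 50 s. In cedar the target fraction is the exponential of minus the count, less the exponential of minus the selectivity factor times the count, all over the selectivity factor less one. Activation takes its mean life off the time, so cedar's count was 4.51, and that gave 3.66 %.

Last I spread the feed. In maple, substrate settles within about 10.0 s, shorter than the 50.0 s of dosing. The lag of 4.85 s is shorter than those 50.0 s, so for the end of maple I took the plain count. Its substrate fraction then holds near one over the count, and target climbs toward one over the selectivity factor times the count, 17.5 %. My choice was maple.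

The forecast gave 3.33 % for birch, 3.9 % for cedar, 13.4 % for oak and 17.4 % for maple, chose maple, and called cedar “well past the maximum”. Its cedar stood higher than mine, and so did its oak.

The flask gave 3.33 % in birch, 3.91 % in cedar, 13.4 % in oak and 17.4 % in maple, so maple came first. With the step from target to over-reaction product struck out, cedar reached 98.8 %, more than maple's 17.4 %. Maple ended with 20.2 % of its substrate, and one over the plain count is 20.0 %. Cedar left until 500 s has a count of 49.5, for which the closed-vessel expression leaves hardly any target, and cedar then held 0 %.

Its constants were set for the occasion, and the outcome is calculated.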